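Atom numbers follow the ring path: C1 vinyl Me, C2=C3, C4, C5-OH, C6-Me, C7, C8-OH, C9-Me, C10, C11, C12-Me, C13, C14, C15-Me2, C16, C17, C18, C19, C20. Rings: A = C3–C7; B = C2, C3, C7–C9, C18–C20; C = C9–C12, C17, C18; D = C12–C17.
Enabling feature: rings C/D form a trans-decalin in which quaternary C12 adjoins the C17 methine and C15 can be a carbonyl carbon. The first cuts are therefore C12–C17 and C13–C14, giving a C12=C13 vinyl sulfone on the C9 arm and a C14=C15(OSi)–C16=C17 diene on C18.
Next cuts: C7=C8 (carbonyl coupling) and C20–C2 (B-alkyl Suzuki) open ring B into ring-A enol triflate 6 and block 18. Block 18 comes from a Diels–Alder cyclohexene (bonds C9–C18, C10–C11) by cleaving C12=C19.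
Forward order: ring A is bought, ring B is closed in steps 14 and 16, rings C and D form together in step 24, then the C15 gem-dimethyl group and deprotection.
Stereochemistry: C5 from Cu-catalysed borylation, with C6 following by equilibration. C9/C18 from a catalytic asymmetric Diels–Alder reaction. C7/C8 from syn-hydroboration anti to the C6 methyl. C12/C17 from the chair-like endo transition state of step 24. The C2=C3 geometry comes from a chelated Z-enol triflate.
Key step: step 24

Assumption: the sense of induction in steps 1 and 8 is taken as drawn. If it proves opposite, the enantiomeric ligand or catalyst is used and nothing else changes.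
Abbreviations: TBS = tert-butyldimethylsilyl, TES = triethylsilyl. "Up/down on ring B" refers to the face that carries 7-H, 8-O and 18-H in the target.

Step 1
Reactants: 1 2-methylcyclopent-2-en-1-one
Product: 3 (2S,3R)-3-hydroxy-2-methylcyclopentan-1-one, via boryl ketone 2 (not isolated)
Conditions: B2pin2, CuCl/NaOt-Bu/(R,S)-Josiphos (cat.), MeOH, THF, rt; then NaBO3·4H2O, THF–H2O
Reagents that add atoms: bis(pinacolato)diboron CC1(C)OB(OC1(C)C)B1OC(C)(C)C(C)(C)O1; sodium perborate [Na+].[O-]OB=O
Why: Enantioselective copper-catalysed conjugate borylation of a cyclic enone followed by stereoretentive C–B oxidation; the chiral Cu–Bpin species sets C5, and C6, being α to the ketone, settles trans to the C5 substituent.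

Step 2
Reactants: 3 (2S,3R)-3-hydroxy-2-methylcyclopentan-1-one
Product: 4 (2S,3R)-3-(TBS-oxy)-2-methylcyclopentan-1-one
Conditions: TBSCl, imidazole, DMF, rt
Reagents that add atoms: tert-butyldimethylsilyl chloride CC(C)(C)[Si](C)(C)Cl
Why: Standard silyl ether formation under non-basic conditions, which blocks β-elimination of O5 and creates no stereocentre.

Step 3
Reactants: 4 (2S,3R)-3-(TBS-oxy)-2-methylcyclopentan-1-one
Product: 5 (2S,3R)-5-acetyl-3-(TBS-oxy)-2-methylcyclopentan-1-one (enolised at C3 of the target numbering)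
Conditions: LDA (2 equiv), THF, −78 °C; 1-acetylbenzotriazole; NH4Cl
Reagents that add atoms: 1-acetylbenzotriazole CC(=O)n1nnc2ccccc12
Why: Kinetic deprotonation at the unhindered C3 methylene (C6 is tertiary) and C-acylation of the lithium enolate with an N-acylbenzotriazole (crossed Claisen acylation) bring in C2 and C1; the new centre is enolised and without consequence.

Step 4
Reactants: 5 (2S,3R)-5-acetyl-3-(TBS-oxy)-2-methylcyclopentan-1-one
Product: 6 (Z)-1-[(3S,4R)-4-(TBS-oxy)-3-methyl-2-oxocyclopentylidene]ethyl triflate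
Conditions: Tf2O, aq LiOH, toluene, 5 °C
Reagents that add atoms: trifluoromethanesulfonic anhydride O=S(=O)(OS(=O)(=O)C(F)(F)F)C(F)(F)F
Why: O-sulfonylation of the lithium-chelated β-diketonate; the five-membered ring prefers the exocyclic enol double bond, the less hindered acetyl oxygen reacts, and chelation holds it cis to C7=O, so the Z geometry that becomes C2=C3 is fixed here.

Step 5
Reactants: 7 methacrolein; 8 triethyl phosphonoacetate
Product: 9 ethyl (2E)-4-methylpenta-2,4-dienoate
Conditions: NaH, THF, 0 °C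
Reagents that add atoms: none
Why: Horner–Wadsworth–Emmons olefination of an enal with a stabilised phosphonate, which is reliably E-selective.

Step 6
Reactants: 9 ethyl (2E)-4-methylpenta-2,4-dienoate
Product: 10 (2E)-4-methylpenta-2,4-dien-1-ol
Conditions: DIBAL-H (2.2 equiv), CH2Cl2, −78 °C; Rochelle salt
Reagents that add atoms: none
Why: 1,2-Reduction of a conjugated ester with an aluminium hydride leaves the diene untouched.

Step 7
Reactants: 10 (2E)-4-methylpenta-2,4-dien-1-ol
Product: 11 tert-butyl(dimethyl){[(2E)-4-methylpenta-2,4-dien-1-yl]oxy}silane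
Conditions: TBSCl, imidazole, CH2Cl2, rt
Reagents that add atoms: tert-butyldimethylsilyl chloride CC(C)(C)[Si](C)(C)Cl
Why: Silylation of a primary allylic alcohol gives a diene that tolerates the Lewis acid of step 8.

Step 8
Reactants: 11 tert-butyl(dimethyl){[(2E)-4-methylpenta-2,4-dien-1-yl]oxy}silane; 7 methacrolein
Product: 12 (1S,2R)-2-(TBS-oxymethyl)-1,4-dimethylcyclohex-3-ene-1-carbaldehyde
Conditions: (S)-o-tolyl-oxazaborolidine from diphenylprolinol·Tf2NH (15 mol %), CH2Cl2, −78 to −40 °C
Reagents that add atoms: none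
Why: Catalytic enantioselective Diels–Alder reaction of an α-substituted acrolein; the 1-alkyl and 3-methyl groups of the diene both send C11 to the β-carbon C10, the formyl-endo approach puts C8 and C17 cis, and the shielded face of the bound enal sets quaternary C9 and C18 absolutely.

Step 9
Reactants: 12 (1S,2R)-2-(TBS-oxymethyl)-1,4-dimethylcyclohex-3-ene-1-carbaldehyde
Product: 13 [(1S,2R)-2-(TBS-oxymethyl)-1,4-dimethylcyclohex-3-en-1-yl]methanol
Conditions: NaBH4, MeOH, 0 °C
Reagents that add atoms: none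
Why: Borohydride reduction of a non-enolisable aldehyde parks C8 at the alcohol level while the other carbonyl groups are handled.

Step 10
Reactants: 13 [(1S,2R)-2-(TBS-oxymethyl)-1,4-dimethylcyclohex-3-en-1-yl]methanol
Product: 14 TES ether of 13
Conditions: TESCl, imidazole, CH2Cl2, 0 °C
Reagents that add atoms: chlorotriethylsilane CC[Si](Cl)(CC)CC
Why: Silylation with the smaller TES group marks O8 for the selective oxidative release of step 15.

Step 11
Reactants: 14 TES ether of 13
Product: 16 (2R,3S)-2-(TBS-oxymethyl)-3-methyl-6-oxo-3-(TES-oxymethyl)heptanal, via ozonide 15 (not isolated)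
Conditions: O3, CH2Cl2, −78 °C; then PPh3
Reagents that add atoms: ozone [O-][O+]=O
Why: Ozonolysis with reductive work-up cleaves the only alkene (C12=C19) and delivers two differentiated carbonyl groups, the C12 methyl ketone and the C19 aldehyde.

Step 12
Reactants: 16 (2R,3S)-2-(TBS-oxymethyl)-3-methyl-6-oxo-3-(TES-oxymethyl)heptanal
Product: 17 (5S,6R)-6-(TBS-oxymethyl)-5-methyl-5-(TES-oxymethyl)oct-7-en-2-one
Conditions: MePPh3Br, KHMDS (1 equiv of ylide), THF, −78 to 0 °C
Reagents that add atoms: methyltriphenylphosphonium bromide C[P+](c1ccccc1)(c1ccccc1)c1ccccc1.[Br-]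
Why: Wittig methylenation with one equivalent of ylide at low temperature takes the aldehyde in preference to the methyl ketone, adds C20 and is fast enough to leave the α-centre C18 untouched.

Step 13
Reactants: 17 (5S,6R)-6-(TBS-oxymethyl)-5-methyl-5-(TES-oxymethyl)oct-7-en-2-one
Product: 18 ethylene ketal of 17
Conditions: (TMSOCH2)2, TMSOTf (cat.), CH2Cl2, −78 °C
Reagents that add atoms: 1,2-bis(trimethylsilyloxy)ethane C[Si](C)(C)OCCO[Si](C)(C)C
Why: Aprotic TMSOTf-catalysed ketalisation masks the C12 ketone for the reductive coupling of step 16 without touching either silyl ether.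

Step 14
Reactants: 18 ethylene ketal of 17; 6 (Z)-enol triflate
Product: 20 Z-enone carrying the C8–C12/C17–C20 block on C2, via B-alkyl-9-BBN 19 (not isolated)
Conditions: 9-BBN, THF, rt; then 6, PdCl2(dppf), AsPh3 (cat.), Cs2CO3, DMF–H2O, 50 °C
Reagents that add atoms: 9-borabicyclo[3.3.1]nonane [H]B1C2CCCC1CCC2
Why: Anti-Markovnikov hydroboration of the only alkene and B-alkyl Suzuki–Miyaura coupling form C20–C2 with retention of the triflate geometry, so C20 ends cis to C7 on the tetrasubstituted C2=C3 bond.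

Step 15
Reactants: 20 Z-enone carrying the C8–C12/C17–C20 block on C2
Product: 21 keto aldehyde (C8 aldehyde and C7 enone carbonyl)
Conditions: (COCl)2, DMSO, CH2Cl2, −78 to −35 °C; Et3N
Reagents that add atoms: none
Why: Under Swern conditions a primary triethylsilyl ether is attacked by the activated sulfoxide and oxidised directly to the aldehyde, whereas TBS ethers, the ketal and the enone remain.

Step 16
Reactants: 21 keto aldehyde
Product: 22 5-8 bicyclic diene (C2=C3 and C7=C8)
Conditions: TiCl3(DME)1.5, Zn–Cu, DME, reflux, slow addition of 21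
Reagents that add atoms: none
Why: Intramolecular McMurry coupling joins C7 and C8 and deoxygenates the titanium pinacolate; the preformed Z C2=C3 bond holds both carbonyl groups on one side, the eight-membered ring allows only the Z C7=C8 bond, and silyl ethers and the ketal are tolerated.

Step 17
Reactants: 22 5-8 bicyclic diene
Product: 24 bicyclic C8 alcohol, via alkylborane 23 (not isolated)
Conditions: BH3·THF (slight excess), THF, 0 °C; then NaOH, H2O2
Reagents that add atoms: borane–tetrahydrofuran [BH3-][O+]1CCCC1; hydrogen peroxide OO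
Why: Hydroboration–oxidation places boron on the CH terminus C8 and hydrogen on C7 in a syn addition to the open face opposite the C6 methyl, which puts 7-H and 8-OH on the same face of ring B and C8 cis to the C6 methyl; the tetrasubstituted C2=C3 bond reacts more slowly and the oxidation is retentive.

Step 18
Reactants: 24 bicyclic C8 alcohol
Product: 25 bicyclic 5,8-bis-TBS ether
Conditions: TBSOTf, 2,6-lutidine, CH2Cl2, 0 °C
Reagents that add atoms: tert-butyldimethylsilyl triflate CC(C)(C)[Si](C)(C)OS(=O)(=O)C(F)(F)F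
Why: The silyl triflate silylates the hindered neopentyl-type alcohol; a silyl group is chosen over an acetal because O8 must survive the Lewis acid of step 27.

Step 19
Reactants: 25 bicyclic 5,8-bis-TBS ether
Product: 26 bicyclic hydroxy ketone (C12 ketone and C17 alcohol)
Conditions: AcOH–THF–H2O (3:1:1), 35 °C
Reagents that add atoms: water O
Why: Mild acid hydrolysis removes the ketal and the primary TBS ether in one operation, while the two secondary TBS ethers, one of them neopentyl-like, hydrolyse far more slowly.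

Step 20
Reactants: 26 bicyclic hydroxy ketone; 27 diethyl (phenylsulfonyl)methylphosphonate
Product: 28 (E)-vinyl sulfone alcohol
Conditions: 27, NaH, THF, 0 °C; then 26, 0 to 50 °C
Reagents that add atoms: none
Why: Horner–Wadsworth–Emmons olefination of the methyl ketone with the preformed sulfonyl phosphonate anion, which is too weak a base to deprotonate the free alcohol; the E isomer (chain trans to sulfonyl) should prevail and the Z isomer is removed by chromatography.

Step 21
Reactants: 28 (E)-vinyl sulfone alcohol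
Product: 29 C17 aldehyde
Conditions: DMP, CH2Cl2, rt
Reagents that add atoms: none
Why: Periodinane oxidation of the primary alcohol under neutral conditions spares the vinyl sulfone, the alkene and the configuration at C18.

Step 22
Reactants: 29 C17 aldehyde; 30 1-(triphenylphosphoranylidene)propan-2-one
Product: 31 (E)-enone (C17=C16–C15(=O)–C14H3)
Conditions: toluene, 90 °C
Reagents that add atoms: none
Why: Wittig reaction with a stabilised, non-basic ylide gives the E-enone, adds C16–C14 and does not epimerise C18.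

Step 23
Reactants: 31 (E)-enone
Product: 32 silyloxydiene–vinyl sulfone (cycloaddition precursor)
Conditions: TBSOTf, Et3N, CH2Cl2, 0 °C
Reagents that add atoms: tert-butyldimethylsilyl triflate CC(C)(C)[Si](C)(C)OS(=O)(=O)C(F)(F)F
Why: Soft enolisation and silylation of the methyl ketone at its only enolisable position (C14) gives the cross-conjugated 2-silyloxydiene; triethylamine is too weak to isomerise the vinyl sulfone.

Step 24
Reactants: 32 silyloxydiene–vinyl sulfone
Product: 33 tetracyclic C13 sulfone with C15 silyl enol ether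
Conditions: toluene (0.01 M), BHT, propylene oxide, silylated sealed tube, 190 °C
Reagents that add atoms: none
Why: Thermal, concerted but asynchronous [4+2] cycloaddition within the 1,7,9-decatriene C13=C12–C11–C10–C9–C18–C17=C16–C15=C14; the closest known reaction type is the type 1 intramolecular Diels–Alder reaction of decatrienes bearing a sulfonyl group at the dienophile terminus. Ring D closes as the new cyclohexene through C12–C17 and C13–C14, and ring C closes in the fused mode as the six-membered ring completed by the four-atom tether C11–C10–C9–C18. The silyloxy group makes C14 the nucleophilic diene terminus and the sulfonyl group makes C12 the electrophilic alkene carbon, so the pairing is electronically mismatched, but the matched pairing (C14 to C12) would give a bridged bicyclo[4.3.1]decene that a four-atom tether on an E-diene cannot reach, hence the tether decides the regiochemistry at the price of a high temperature. C17 is set by the chair-like tether, in which C8, C19 and the diene are equatorial, the C9 methyl is axial and 17-H comes out anti to 18-H; C12 is set by the anti (trans-decalin) folding, in which the C12 methyl and, because of the E geometry, the sulfonyl group lie endo over the diene; C13 (sulfonyl cis to the C12 methyl) follows from suprafacial addition and is erased in step 25. The step needs trans- over cis-fused closure and one diene face: the first rests on the endo preference of the E-sulfonyl group and the all-chair, product-like geometry, the second on the trans disposition of the two arms on ring B, which leaves only one chair with both ring-B bonds equatorial. The hindered phenol, the epoxide acid scavenger and the silylated glass protect the dienol ether, while the tetrasubstituted C2=C3 bond and the TBS ethers are inert.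

Step 25
Reactants: 33 tetracyclic C13 sulfone with C15 silyl enol ether
Product: 35 tetracyclic C13=C14–C15 enone, via sulfonyl ketone 34 (not isolated)
Conditions: K2CO3, MeOH–THF, rt
Reagents that add atoms: none
Why: Base-catalysed methanolysis of the silyl enol ether unmasks the C15 ketone, to which the sulfonyl group is β, so E1cB loss of benzenesulfinate follows and removes the activating group without a reducing metal; C12 is quaternary and C17 is β to the carbonyl, so neither can epimerise.

Step 26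
Reactants: 35 tetracyclic C13=C14–C15 enone
Product: 36 tetracyclic C15 ketone
Conditions: H2 (1 atm), Pd/C, EtOAc, rt
Reagents that add atoms: none
Why: Catalytic hydrogenation saturates the disubstituted enone double bond, whereas the hindered tetrasubstituted C2=C3 bond is not reduced at atmospheric pressure.

Step 27
Reactants: 36 tetracyclic C15 ketone
Product: 37 5,8-bis-TBS ether of the target
Conditions: Me2Zn, TiCl4 (Me2TiCl2 formed in situ), CH2Cl2, −30 °C to rt
Reagents that add atoms: dimethylzinc C[Zn]C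
Why: Direct geminal dimethylation of a ketone with Me2TiCl2 (methyl addition, ionisation of the tertiary titanium alkoxide, second methyl transfer) acts on the only carbonyl group, an unhindered cyclohexanone, and hindered secondary silyl ethers withstand the reagent.

Step 28
Reactants: 37 5,8-bis-TBS ether of the target
Product: 38 target CNP0213887.1
Conditions: HF·pyridine, THF, 0 °C to rt
Reagents that add atoms: none
Why: Fluoride-driven cleavage of both silyl ethers liberates the C5 and C8 alcohols without touching any stereocentre or the tetrasubstituted alkene.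

Compound list
1 | 2-methylcyclopent-2-en-1-one | CC1=CCCC1=O | starting material
2 | (2S,3R)-2-methyl-3-(4,4,5,5-tetramethyl-1,3,2-dioxaborolan-2-yl)cyclopentan-1-one | C1C[C@@H](B2OC(C)(C)C(C)(C)O2)[C@H](C)C1=O | intermediate
3 | (2S,3R)-3-hydroxy-2-methylcyclopentan-1-one | C1C[C@@H](O)[C@H](C)C1=O | intermediate
4 | (2S,3R)-3-(TBS-oxy)-2-methylcyclopentan-1-one | C1C[C@@H](O[Si](C)(C)C(C)(C)C)[C@H](C)C1=O | intermediate
5 | (2S,3R)-5-acetyl-3-(TBS-oxy)-2-methylcyclopentan-1-one (acetyl-bearing carbon enolised) | CC(=O)C1C[C@@H](O[Si](C)(C)C(C)(C)C)[C@H](C)C1=O | intermediate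
6 | (Z)-1-[(3S,4R)-4-(TBS-oxy)-3-methyl-2-oxocyclopentylidene]ethyl trifluoromethanesulfonate (OTf cis to C=O) | C/C(OS(=O)(=O)C(F)(F)F)=C1\C[C@@H](O[Si](C)(C)C(C)(C)C)[C@H](C)C1=O | intermediate
7 | methacrolein | C=C(C)C=O | starting material
8 | triethyl phosphonoacetate | CCOC(=O)CP(=O)(OCC)OCC | starting material
9 | ethyl (2E)-4-methylpenta-2,4-dienoate | C=C(C)/C=C/C(=O)OCC | intermediate
10 | (2E)-4-methylpenta-2,4-dien-1-ol | C=C(C)/C=C/CO | intermediate
11 | tert-butyl(dimethyl){[(2E)-4-methylpenta-2,4-dien-1-yl]oxy}silane | C=C(C)/C=C/CO[Si](C)(C)C(C)(C)C | intermediate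
12 | (1S,2R)-2-(TBS-oxymethyl)-1,4-dimethylcyclohex-3-ene-1-carbaldehyde (CHO and CH2OTBS cis) | O=C[C@@]1(C)CCC(C)=C[C@H]1CO[Si](C)(C)C(C)(C)C | intermediate
13 | [(1S,2R)-2-(TBS-oxymethyl)-1,4-dimethylcyclohex-3-en-1-yl]methanol | OC[C@@]1(C)CCC(C)=C[C@H]1CO[Si](C)(C)C(C)(C)C | intermediate
14 | TES ether of 13 | CC[Si](CC)(CC)OC[C@@]1(C)CCC(C)=C[C@H]1CO[Si](C)(C)C(C)(C)C | intermediate
15 | secondary ozonide of 14 (1,2,4-trioxolane across C12/C19, both acetal carbons unassigned) | CC[Si](CC)(CC)OC[C@@]1(C)CCC2(C)OOC(O2)[C@H]1CO[Si](C)(C)C(C)(C)C | intermediate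
16 | (2R,3S)-2-(TBS-oxymethyl)-3-methyl-6-oxo-3-(TES-oxymethyl)heptanal | CC[Si](CC)(CC)OC[C@@](C)(CCC(C)=O)[C@H](CO[Si](C)(C)C(C)(C)C)C=O | intermediate
17 | (5S,6R)-6-(TBS-oxymethyl)-5-methyl-5-(TES-oxymethyl)oct-7-en-2-one | CC[Si](CC)(CC)OC[C@@](C)(CCC(C)=O)[C@H](CO[Si](C)(C)C(C)(C)C)C=C | intermediate
18 | ethylene ketal of 17 | CC[Si](CC)(CC)OC[C@@](C)(CCC1(C)OCCO1)[C@H](CO[Si](C)(C)C(C)(C)C)C=C | intermediate
19 | B-alkyl-9-BBN from 18 (boron on C20) | CC[Si](CC)(CC)OC[C@@](C)(CCC1(C)OCCO1)[C@H](CO[Si](C)(C)C(C)(C)C)CCB1C2CCCC1CCC2 | intermediate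
20 | Z-enone: ring A with C7=O, 6-Me/5-OTBS trans, C3=C2(Me)–C20H2–C19H2–C18 with C20 cis to C7; C18 bears CH2OTBS; C9 bears Me, CH2OTES and the ketal chain | CC[Si](CC)(CC)OC[C@@](C)(CCC1(C)OCCO1)[C@H](CO[Si](C)(C)C(C)(C)C)CC/C(C)=C1/C[C@@H](O[Si](C)(C)C(C)(C)C)[C@H](C)C1=O | intermediate
21 | keto aldehyde: as 20 with C8 as CHO | O=C[C@@](C)(CCC1(C)OCCO1)[C@H](CO[Si](C)(C)C(C)(C)C)CC/C(C)=C1/C[C@@H](O[Si](C)(C)C(C)(C)C)[C@H](C)C1=O | intermediate
22 | 5-8 bicyclic diene: C2=C3 and C7=C8 both Z in ring B, 5-OTBS/6-Me trans, C9 Me and ketal chain, C18 CH2OTBS trans to the C9 chain | C/C1=C2\C[C@@H](O[Si](C)(C)C(C)(C)C)[C@H](C)/C2=C/[C@@](C)(CCC3(C)OCCO3)[C@H](CO[Si](C)(C)C(C)(C)C)CC1 | intermediate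
23 | C8 alkylborane (BH2 and 7-H on the same face of ring B) | C/C1=C2\C[C@@H](O[Si](C)(C)C(C)(C)C)[C@H](C)[C@@H]2[C@@H](B)[C@@](C)(CCC3(C)OCCO3)[C@H](CO[Si](C)(C)C(C)(C)C)CC1 | intermediate
24 | bicyclic C8 alcohol: 7-H, 8-OH, C10 and 18-H up, 9-Me and C17 down on ring B; C8 cis to 6-Me on ring A | C/C1=C2\C[C@@H](O[Si](C)(C)C(C)(C)C)[C@H](C)[C@@H]2[C@@H](O)[C@@](C)(CCC3(C)OCCO3)[C@H](CO[Si](C)(C)C(C)(C)C)CC1 | intermediate
25 | 8-O-TBS ether of 24 | C/C1=C2\C[C@@H](O[Si](C)(C)C(C)(C)C)[C@H](C)[C@@H]2[C@@H](O[Si](C)(C)C(C)(C)C)[C@@](C)(CCC3(C)OCCO3)[C@H](CO[Si](C)(C)C(C)(C)C)CC1 | intermediate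
26 | bicyclic hydroxy ketone: C9 CH2CH2C(O)CH3, C18 CH2OH, 5,8-bis-OTBS | C/C1=C2\C[C@@H](O[Si](C)(C)C(C)(C)C)[C@H](C)[C@@H]2[C@@H](O[Si](C)(C)C(C)(C)C)[C@@](C)(CCC(C)=O)[C@H](CO)CC1 | intermediate
27 | diethyl (phenylsulfonyl)methylphosphonate | CCOP(=O)(CS(=O)(=O)c1ccccc1)OCC | starting material
28 | (E)-vinyl sulfone alcohol: C9 CH2CH2C(Me)=CHSO2Ph, C18 CH2OH | C/C1=C2\C[C@@H](O[Si](C)(C)C(C)(C)C)[C@H](C)[C@@H]2[C@@H](O[Si](C)(C)C(C)(C)C)[C@@](C)(CC/C(C)=C/S(=O)(=O)c3ccccc3)[C@H](CO)CC1 | intermediate
29 | C17 aldehyde of 28 | C/C1=C2\C[C@@H](O[Si](C)(C)C(C)(C)C)[C@H](C)[C@@H]2[C@@H](O[Si](C)(C)C(C)(C)C)[C@@](C)(CC/C(C)=C/S(=O)(=O)c3ccccc3)[C@H](C=O)CC1 | intermediate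
30 | 1-(triphenylphosphoranylidene)propan-2-one | CC(=O)C=P(c1ccccc1)(c1ccccc1)c1ccccc1 | starting material
31 | (E)-enone: C18 bears (E)-CH=CH–C(O)CH3 | C/C1=C2\C[C@@H](O[Si](C)(C)C(C)(C)C)[C@H](C)[C@@H]2[C@@H](O[Si](C)(C)C(C)(C)C)[C@@](C)(CC/C(C)=C/S(=O)(=O)c3ccccc3)[C@H](/C=C/C(C)=O)CC1 | intermediate
32 | cycloaddition precursor: 5-8 bicycle with (E)-vinyl sulfone arm on C9 and (E)-3-(TBS-oxy)buta-1,3-dienyl arm on C18 | C/C1=C2\C[C@@H](O[Si](C)(C)C(C)(C)C)[C@H](C)[C@@H]2[C@@H](O[Si](C)(C)C(C)(C)C)[C@@](C)(CC/C(C)=C/S(=O)(=O)c3ccccc3)[C@H](/C=C/C(=C)O[Si](C)(C)C(C)(C)C)CC1 | intermediate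
33 | cycloadduct: 5-8-6-6 tetracycle, trans C/D fusion, 13-SO2Ph cis to 12-Me, C15=C16 TBS enol ether | C/C1=C2\C[C@@H](O[Si](C)(C)C(C)(C)C)[C@H](C)[C@@H]2[C@@H](O[Si](C)(C)C(C)(C)C)[C@@]2(C)CC[C@]3(C)[C@@H](S(=O)(=O)c4ccccc4)CC(O[Si](C)(C)C(C)(C)C)=C[C@H]3[C@@H]2CC1 | intermediate
34 | 13-phenylsulfonyl C15 ketone | C/C1=C2\C[C@@H](O[Si](C)(C)C(C)(C)C)[C@H](C)[C@@H]2[C@@H](O[Si](C)(C)C(C)(C)C)[C@@]2(C)CC[C@]3(C)[C@@H](S(=O)(=O)c4ccccc4)CC(=O)C[C@H]3[C@@H]2CC1 | intermediate
35 | tetracyclic enone C13=C14–C15=O | C/C1=C2\C[C@@H](O[Si](C)(C)C(C)(C)C)[C@H](C)[C@@H]2[C@@H](O[Si](C)(C)C(C)(C)C)[C@@]2(C)CC[C@]3(C)C=CC(=O)C[C@H]3[C@@H]2CC1 | intermediate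
36 | tetracyclic C15 ketone | C/C1=C2\C[C@@H](O[Si](C)(C)C(C)(C)C)[C@H](C)[C@@H]2[C@@H](O[Si](C)(C)C(C)(C)C)[C@@]2(C)CC[C@]3(C)CCC(=O)C[C@H]3[C@@H]2CC1 | intermediate
37 | 5,8-bis-TBS ether of the target | C/C1=C2\C[C@@H](O[Si](C)(C)C(C)(C)C)[C@H](C)[C@@H]2[C@@H](O[Si](C)(C)C(C)(C)C)[C@@]2(C)CC[C@]3(C)CCC(C)(C)C[C@H]3[C@@H]2CC1 | intermediate
38 | CNP0213887.1 (5R,6R,7S,8R,9S,12S,17S,18S in the path numbering, C2=C3 Z) | C/C1=C2\C[C@@H](O)[C@H](C)[C@@H]2[C@@H](O)[C@@]2(C)CC[C@]3(C)CCC(C)(C)C[C@H]3[C@@H]2CC1 | target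

Total step count: 28. Longest linear sequence: 24 steps (steps 5–28); steps 1–4 form the second branch.

Steps most likely to fail

Step 24. The trisubstituted dienophile has to build a quaternary carbon against the polarity of the diene. The cycloaddition may therefore be slower than thermal loss of the dienol ether, and the cis-fused mode may compete. The fallback exchanges the activating group for one that a Lewis acid can switch on. Ketone 26 is olefinated with diethyl [(pyridin-2-ylsulfonyl)methyl]phosphonate (NaH, THF) to the 2-pyridyl vinyl sulfone alcohol F1. This is oxidised with DMP to the aldehyde F2, extended with 30 to the enone F3 and silylated (TBSOTf, Et3N) to the silyloxydiene F4. N,O-chelation of the pyridylsulfonyl group to Cu(OTf)2 (CH2Cl2, molecular sieves, 0 °C to rt) lowers the dienophile LUMO, so the same two bonds can form without heating and give the pyridylsulfonyl cycloadduct F5. K2CO3 in MeOH then expels pyridine-2-sulfinate and returns to 35.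

Step 16. Closing an eight-membered ring between a hindered enone carbonyl and a neopentyl aldehyde may lose out to intermolecular coupling, to simple carbonyl reduction, or may stop at the pinacol stage. The fallback separates C–C bond formation from deoxygenation. SmI2 (THF, t-BuOH, high dilution) couples 21 to the cis-7,8-diol F6, with C8 entering anti to the C6 methyl. Thiocarbonyldiimidazole converts F6 into the cyclic thionocarbonate F7. A Corey–Winter elimination with 1,3-dimethyl-2-phenyl-1,3,2-diazaphospholidine at 40 °C then gives 22 by syn elimination, whatever face the diol occupies.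

Step 17. Attack at the neopentyl C8 may be sluggish. The first-formed alkylborane or excess borane may also add to the tetrasubstituted C2=C3 bond, so chemoselectivity could be lost. The fallback replaces hydroboration by osmylation and radical deoxygenation. OsO4 (pyridine, then NaHSO3) takes the less substituted C7=C8 bond of 22 from the face opposite the C6 methyl and gives the cis-7,8-diol F8, the C7,C8-diastereomer of the diol named above. Thiocarbonyldiimidazole gives the cyclic thionocarbonate F9. Bu3SnH/AIBN (a Barton–McCombie-type cleavage) breaks the tertiary allylic C7–O bond, and hydrogen is delivered to C7 from the same open face, giving the stannyl thiolcarbonate F10. Methanolysis of F10 (K2CO3, MeOH) returns to 24.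

Further compounds
F1 | step 24 | (E)-2-pyridyl vinyl sulfone alcohol (28 with pyridin-2-yl for phenyl) | C/C1=C2\C[C@@H](O[Si](C)(C)C(C)(C)C)[C@H](C)[C@@H]2[C@@H](O[Si](C)(C)C(C)(C)C)[C@@](C)(CC/C(C)=C/S(=O)(=O)c3ccccn3)[C@H](CO)CC1
F2 | step 24 | C17 aldehyde of F1 | C/C1=C2\C[C@@H](O[Si](C)(C)C(C)(C)C)[C@H](C)[C@@H]2[C@@H](O[Si](C)(C)C(C)(C)C)[C@@](C)(CC/C(C)=C/S(=O)(=O)c3ccccn3)[C@H](C=O)CC1
F3 | step 24 | (E)-enone of the pyridylsulfonyl series | C/C1=C2\C[C@@H](O[Si](C)(C)C(C)(C)C)[C@H](C)[C@@H]2[C@@H](O[Si](C)(C)C(C)(C)C)[C@@](C)(CC/C(C)=C/S(=O)(=O)c3ccccn3)[C@H](/C=C/C(C)=O)CC1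
F4 | step 24 | silyloxydiene of the pyridylsulfonyl series | C/C1=C2\C[C@@H](O[Si](C)(C)C(C)(C)C)[C@H](C)[C@@H]2[C@@H](O[Si](C)(C)C(C)(C)C)[C@@](C)(CC/C(C)=C/S(=O)(=O)c3ccccn3)[C@H](/C=C/C(=C)O[Si](C)(C)C(C)(C)C)CC1
F5 | step 24 | pyridylsulfonyl cycloadduct (33 with pyridin-2-yl for phenyl) | C/C1=C2\C[C@@H](O[Si](C)(C)C(C)(C)C)[C@H](C)[C@@H]2[C@@H](O[Si](C)(C)C(C)(C)C)[C@@]2(C)CC[C@]3(C)[C@@H](S(=O)(=O)c4ccccn4)CC(O[Si](C)(C)C(C)(C)C)=C[C@H]3[C@@H]2CC1
F6 | step 16 | cis-7,8-diol from pinacol coupling (both OH down on ring B, C8 trans to 6-Me) | C/C1=C2\C[C@@H](O[Si](C)(C)C(C)(C)C)[C@H](C)[C@@]2(O)[C@H](O)[C@@](C)(CCC3(C)OCCO3)[C@H](CO[Si](C)(C)C(C)(C)C)CC1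
F7 | step 16 | cyclic 7,8-thionocarbonate of F6 | C/C1=C2\C[C@@H](O[Si](C)(C)C(C)(C)C)[C@H](C)[C@]23OC(=S)O[C@@H]3[C@@](C)(CCC4(C)OCCO4)[C@H](CO[Si](C)(C)C(C)(C)C)CC1
F8 | step 17 | cis-7,8-diol from osmylation (both OH up on ring B, C8 cis to 6-Me) | C/C1=C2\C[C@@H](O[Si](C)(C)C(C)(C)C)[C@H](C)[C@]2(O)[C@@H](O)[C@@](C)(CCC3(C)OCCO3)[C@H](CO[Si](C)(C)C(C)(C)C)CC1
F9 | step 17 | cyclic 7,8-thionocarbonate of F8 | C/C1=C2\C[C@@H](O[Si](C)(C)C(C)(C)C)[C@H](C)[C@@]23OC(=S)O[C@H]3[C@@](C)(CCC4(C)OCCO4)[C@H](CO[Si](C)(C)C(C)(C)C)CC1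
F10 | step 17 | 8-O-[(tributylstannylthio)carbonyl] derivative of 24 | C/C1=C2\C[C@@H](O[Si](C)(C)C(C)(C)C)[C@H](C)[C@@H]2[C@@H](OC(=O)S[Sn](CCCC)(CCCC)CCCC)[C@@](C)(CCC3(C)OCCO3)[C@H](CO[Si](C)(C)C(C)(C)C)CC1
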